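Everything rests on disconnecting the C4–C4a bond of ring C. Ring A of the target is fully substituted, so in an open-chain (S)-3-aryloxy-3-phenylpropanoic acid that already carries O1, both benzyl arms and both protected phenols, C4a is the only free ring carbon; it lies ortho to O1 and C5–O and para to C7–O. One intramolecular Friedel–Crafts acylation therefore closes ring C with no regiochemical choice and leaves untouched the C2 stereocentre, set earlier by Mitsunobu inversion of a chiral-pool alcohol. Before that, a salicylate acetonide masks C4a and differentiates O1 from C5–O while the arms are installed, and the acid is unveiled from a homoallyl chain, which avoids the elimination that a β-hydroxy ester would suffer.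

Key step: step 7

Remark: 1, the acetonide of 2,4,6-trihydroxybenzoic acid, is taken as a catalogue compound.

Step 1
Reactants: 1 5,7-dihydroxy-2,2-dimethyl-4H-1,3-benzodioxin-4-one; 2 2-(benzyloxy)benzyl alcohol (2.3 equiv)
Product: 3 6,8-bis[2-(benzyloxy)benzyl]-5,7-dihydroxy-2,2-dimethyl-4H-1,3-benzodioxin-4-one
Conditions: TsOH·H2O (10 mol %), MeCN, 50 °C
Reagents that add atoms: 2-(benzyloxy)benzyl alcohol (2), OCc1ccccc1OCc1ccccc1
Why: Friedel–Crafts benzylation: the acid ionises the ortho-alkoxybenzyl alcohol to a stabilised benzyl cation that attacks C6 and C8, the only unsubstituted carbons of the nucleus (the lactone carbon occupies the third one), so the reaction can be driven to the bis-adduct without over-alkylation.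

Step 2
Reactants: 3 6,8-bis[2-(benzyloxy)benzyl]-5,7-dihydroxy-2,2-dimethyl-4H-1,3-benzodioxin-4-one; 4 benzyl bromide (3 equiv)
Product: 5 5,7-bis(benzyloxy)-6,8-bis[2-(benzyloxy)benzyl]-2,2-dimethyl-4H-1,3-benzodioxin-4-one
Conditions: K2CO3, DMF, 60 °C
Reagents that add atoms: benzyl bromide (4), BrCc1ccccc1
Why: Williamson ether synthesis run to exhaustion on both phenols (the chelated C5 hydroxyl needs the warming), so no regiochemical choice arises, and the acetonide is inert to carbonate in dry DMF.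

Step 3
Reactants: 5 5,7-bis(benzyloxy)-6,8-bis[2-(benzyloxy)benzyl]-2,2-dimethyl-4H-1,3-benzodioxin-4-one
Product: 7 3,5-bis(benzyloxy)-2,4-bis[2-(benzyloxy)benzyl]phenol, via hydroxybenzoic acid 6 (not isolated)
Conditions: KOH, dioxane/H2O, 80 °C; then aq. HCl (pH 2), 60 °C
Reagents that add atoms: none
Why: Saponification of the activated acetonide lactone expels acetone, and the resulting 2-hydroxy-4,6-dialkoxybenzoic acid should undergo protodecarboxylation by ipso-protonation on gentle warming in acid, which frees the carbon between the two outer oxygens and leaves a single phenol; benzyl ethers are inert to both stages.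

Step 4
Reactants: 7 3,5-bis(benzyloxy)-2,4-bis[2-(benzyloxy)benzyl]phenol; 8 (R)-1-phenylbut-3-en-1-ol
Product: 9 1,3-bis(benzyloxy)-2,4-bis[2-(benzyloxy)benzyl]-5-{[(1S)-1-phenylbut-3-en-1-yl]oxy}benzene
Conditions: PPh3, DIAD, toluene, 0 °C to rt
Reagents that add atoms: (R)-1-phenylbut-3-en-1-ol (8), C=CC[C@@H](O)c1ccccc1
Why: Mitsunobu reaction: the only free phenoxide displaces the alkoxyphosphonium of 8 in an SN2 step, so the (R)-carbinol is inverted to the (S)-aryl ether, and with no acidifying carbonyl next to the carbinol the elimination typical of 3-hydroxy-3-arylpropanoates is suppressed.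

Step 5
Reactants: 9 1,3-bis(benzyloxy)-2,4-bis[2-(benzyloxy)benzyl]-5-{[(1S)-1-phenylbut-3-en-1-yl]oxy}benzene
Product: 11 (3S)-3-{3,5-bis(benzyloxy)-2,4-bis[2-(benzyloxy)benzyl]phenoxy}-3-phenylpropanal, via diol 10 (not isolated)
Conditions: OsO4 (2 mol %), NaIO4, 2,6-lutidine, dioxane/H2O, rt
Reagents that add atoms: osmium tetroxide OsO4, O=[Os](=O)(=O)=O (supplies the aldehyde oxygen and is regenerated by NaIO4, [Na+].[O-]I(=O)(=O)=O)
Why: Lemieux–Johnson oxidation: catalytic dihydroxylation of the only alkene and periodate cleavage of the diol, both of which leave aryl ethers alone, while the lutidine-buffered medium should keep the aldehyde from losing its aryloxide by β-elimination; the crude aldehyde is used at once.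

Step 6
Reactants: 11 (3S)-3-{3,5-bis(benzyloxy)-2,4-bis[2-(benzyloxy)benzyl]phenoxy}-3-phenylpropanal
Product: 12 (3S)-3-{3,5-bis(benzyloxy)-2,4-bis[2-(benzyloxy)benzyl]phenoxy}-3-phenylpropanoic acid
Conditions: NaClO2, NaH2PO4, 2-methyl-2-butene (large excess), t-BuOH/H2O, 0 °C to rt
Reagents that add atoms: sodium chlorite NaClO2, [Na+].[O-]Cl=O
Why: Pinnick oxidation at about pH 4 takes the aldehyde to the acid without base-induced loss of the aryloxide, and the alkene scavenger traps HOCl before it can chlorinate C4a.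

Step 7
Reactants: 12 (3S)-3-{3,5-bis(benzyloxy)-2,4-bis[2-(benzyloxy)benzyl]phenoxy}-3-phenylpropanoic acid
Product: 14 (2S)-5,7-bis(benzyloxy)-6,8-bis[2-(benzyloxy)benzyl]-2-phenylchroman-4-one, via acyl trifluoroacetate 13 (not isolated)
Conditions: (CF3CO)2O (1.2 equiv), CH2Cl2, −20 to 0 °C; NaHCO3 quench
Reagents that add atoms: none
Why: The acid and (CF3CO)2O give the mixed anhydride 13, which, assisted by the CF3CO2H released, acts as an acylium-type electrophile, attacks C4a and rearomatises by proton loss. This is an intramolecular Friedel–Crafts acylation of the kind that converts 3-aryloxypropanoic acids into chroman-4-ones. Ring C closes as a six-membered ring, exo with respect to the acyl C=O and endo with respect to the C4a–C8a arene bond. No stereocentre is formed, and C2 should be carried through unchanged because the C2–O1 bond takes no part and its ionisation is disfavoured by the adjacent CH2–C(=O) group. Site selectivity needs no control element: C4a is the only unsubstituted carbon of ring A and is activated by O1, C5–O and C7–O, whereas attack on an arm ring would require a nine-membered ring. Low temperature, near-stoichiometric anhydride and the absence of a strong Lewis acid are chosen to spare the benzyl ethers and the C2–O1 bond.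

Step 8
Reactants: 14 (2S)-5,7-bis(benzyloxy)-6,8-bis[2-(benzyloxy)benzyl]-2-phenylchroman-4-one
Product: 15 dichamanetin, (2S)-5,7-dihydroxy-6,8-bis(2-hydroxybenzyl)-2-phenylchroman-4-one
Conditions: H2 (1 atm), 10% Pd/C, EtOAc, rt
Reagents that add atoms: none
Why: Hydrogenolysis of the four primary benzyl aryl ethers in neutral medium, where ring C cannot open to the chalcone and C2 should stay (S); the cyclic C2–O1 bond and the diarylmethane C–C bonds cleave much more slowly, so the reaction is stopped after four equivalents of H2.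

Compound list
1 | 5,7-dihydroxy-2,2-dimethyl-4H-1,3-benzodioxin-4-one | CC1(C)OC(=O)c2c(O)cc(O)cc2O1 | starting material
2 | 2-(benzyloxy)benzyl alcohol | OCc1ccccc1OCc1ccccc1 | starting material
3 | 6,8-bis[2-(benzyloxy)benzyl]-5,7-dihydroxy-2,2-dimethyl-4H-1,3-benzodioxin-4-one | CC1(C)OC(=O)c2c(O)c(Cc3ccccc3OCc3ccccc3)c(O)c(Cc3ccccc3OCc3ccccc3)c2O1 | intermediate
4 | benzyl bromide | BrCc1ccccc1 | starting material
5 | 5,7-bis(benzyloxy)-6,8-bis[2-(benzyloxy)benzyl]-2,2-dimethyl-4H-1,3-benzodioxin-4-one | CC1(C)OC(=O)c2c(OCc3ccccc3)c(Cc3ccccc3OCc3ccccc3)c(OCc3ccccc3)c(Cc3ccccc3OCc3ccccc3)c2O1 | intermediate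
6 | 2,4-bis(benzyloxy)-3,5-bis[2-(benzyloxy)benzyl]-6-hydroxybenzoic acid | OC(=O)c1c(OCc2ccccc2)c(Cc2ccccc2OCc2ccccc2)c(OCc2ccccc2)c(Cc2ccccc2OCc2ccccc2)c1O | intermediate (not isolated)
7 | 3,5-bis(benzyloxy)-2,4-bis[2-(benzyloxy)benzyl]phenol | Oc1cc(OCc2ccccc2)c(Cc2ccccc2OCc2ccccc2)c(OCc2ccccc2)c1Cc1ccccc1OCc1ccccc1 | intermediate
8 | (R)-1-phenylbut-3-en-1-ol | C=CC[C@@H](O)c1ccccc1 | starting material
9 | 1,3-bis(benzyloxy)-2,4-bis[2-(benzyloxy)benzyl]-5-{[(1S)-1-phenylbut-3-en-1-yl]oxy}benzene | C=CC[C@@H](c1ccccc1)Oc1cc(OCc2ccccc2)c(Cc2ccccc2OCc2ccccc2)c(OCc2ccccc2)c1Cc1ccccc1OCc1ccccc1 | intermediate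
10 | (4S)-4-{3,5-bis(benzyloxy)-2,4-bis[2-(benzyloxy)benzyl]phenoxy}-4-phenylbutane-1,2-diol (both C2 epimers) | OCC(O)C[C@@H](c1ccccc1)Oc1cc(OCc2ccccc2)c(Cc2ccccc2OCc2ccccc2)c(OCc2ccccc2)c1Cc1ccccc1OCc1ccccc1 | intermediate (not isolated)
11 | (3S)-3-{3,5-bis(benzyloxy)-2,4-bis[2-(benzyloxy)benzyl]phenoxy}-3-phenylpropanal | O=CC[C@@H](c1ccccc1)Oc1cc(OCc2ccccc2)c(Cc2ccccc2OCc2ccccc2)c(OCc2ccccc2)c1Cc1ccccc1OCc1ccccc1 | intermediate
12 | (3S)-3-{3,5-bis(benzyloxy)-2,4-bis[2-(benzyloxy)benzyl]phenoxy}-3-phenylpropanoic acid | OC(=O)C[C@@H](c1ccccc1)Oc1cc(OCc2ccccc2)c(Cc2ccccc2OCc2ccccc2)c(OCc2ccccc2)c1Cc1ccccc1OCc1ccccc1 | intermediate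
13 | (3S)-3-{3,5-bis(benzyloxy)-2,4-bis[2-(benzyloxy)benzyl]phenoxy}-3-phenylpropanoic trifluoroacetic anhydride | FC(F)(F)C(=O)OC(=O)C[C@@H](c1ccccc1)Oc1cc(OCc2ccccc2)c(Cc2ccccc2OCc2ccccc2)c(OCc2ccccc2)c1Cc1ccccc1OCc1ccccc1 | intermediate (not isolated)
14 | (2S)-5,7-bis(benzyloxy)-6,8-bis[2-(benzyloxy)benzyl]-2-phenylchroman-4-one | O=C1C[C@@H](c2ccccc2)Oc2c(Cc3ccccc3OCc3ccccc3)c(OCc3ccccc3)c(Cc3ccccc3OCc3ccccc3)c(OCc3ccccc3)c21 | intermediate
15 | dichamanetin, (2S)-5,7-dihydroxy-6,8-bis(2-hydroxybenzyl)-2-phenylchroman-4-one | O=C1C[C@@H](c2ccccc2)Oc2c(Cc3ccccc3O)c(O)c(Cc3ccccc3O)c(O)c21 | target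

Total step count: 8. Longest linear sequence: 8 steps (1 to 15).

Steps most likely to fail

Step 4. The activated carbinol may dehydrate to the conjugated diene, may partly ionise at the benzylic carbon with erosion of enantiopurity, or may couple sluggishly with the ortho-substituted, weakly acidic phenol. The fallback sets out from 7 and makes the C–O bond by asymmetric allylic substitution instead. The sodium phenoxide of 7 (NaH, THF) and purchased cinnamyl methyl carbonate (COC(=O)OC/C=C/c1ccccc1) with [Ir(cod)Cl]2 and a binaphthol-derived phosphoramidite ligand, whose enantiomer is chosen for the (S) product, should give the branched ether 1,3-bis(benzyloxy)-2,4-bis[2-(benzyloxy)benzyl]-5-{[(1S)-1-phenylprop-2-en-1-yl]oxy}benzene F1. Hydroboration with 9-BBN and oxidation with NaBO3·4H2O gives (3S)-3-{3,5-bis(benzyloxy)-2,4-bis[2-(benzyloxy)benzyl]phenoxy}-3-phenylpropan-1-ol F2. TEMPO (cat.), NaOCl (cat.) and NaClO2 in pH 6.7 phosphate buffer/MeCN oxidise it to the acid, so the fallback returns to the route at 12 and replaces steps 4 to 6.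

Step 7. The acid released may ionise or eliminate the benzylic C2–O1 bond (racemisation, loss of the aryloxide), benzyl groups may be lost or migrate, or C4a may be trifluoroacetylated. The fallback sets out from 12 and forms the same C4–C4a bond with an aryl anion instead of an acyl cation. NBS (MeCN, −20 °C) brominates the only free carbon of ring A to give (3S)-3-{3,5-bis(benzyloxy)-2,4-bis[2-(benzyloxy)benzyl]-6-bromophenoxy}-3-phenylpropanoic acid F3. EDC·HCl, HOBt, MeNHOMe·HCl and i-Pr2NEt convert it into the N-methoxy-N-methylamide (3S)-3-{3,5-bis(benzyloxy)-2,4-bis[2-(benzyloxy)benzyl]-6-bromophenoxy}-N-methoxy-N-methyl-3-phenylpropanamide F4. t-BuLi (2.1 equiv, THF, −100 °C) effects bromine–lithium exchange and Parham-type cyclisation onto the amide, returning to the route at 14.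

Step 1. The second C-benzylation may stall, the benzyl cation source may self-condense, or the acid may open the acetonide and trigger decarboxylation, which would unmask the third ring carbon. The fallback sets out from 2 and uses purchased methyl 2,4,6-trihydroxybenzoate (COC(=O)c1c(O)cc(O)cc1O) in place of 1, an acid-stable block that differentiates the oxygens by chelation. The same acid-catalysed Friedel–Crafts benzylation gives methyl 3,5-bis[2-(benzyloxy)benzyl]-2,4,6-trihydroxybenzoate F5. BnBr (2.1 equiv), K2CO3 in acetone benzylates the para hydroxyl and one ortho hydroxyl, the last one staying chelated to the ester carbonyl, to give methyl 2,4-bis(benzyloxy)-3,5-bis[2-(benzyloxy)benzyl]-6-hydroxybenzoate F6. KOH in aqueous DMSO at 110 °C, then acidification and warming, passes through acid 6 and returns to the route at 7.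

Further compounds
F1 | step 4 | 1,3-bis(benzyloxy)-2,4-bis[2-(benzyloxy)benzyl]-5-{[(1S)-1-phenylprop-2-en-1-yl]oxy}benzene | C=C[C@@H](c1ccccc1)Oc1cc(OCc2ccccc2)c(Cc2ccccc2OCc2ccccc2)c(OCc2ccccc2)c1Cc1ccccc1OCc1ccccc1
F2 | step 4 | (3S)-3-{3,5-bis(benzyloxy)-2,4-bis[2-(benzyloxy)benzyl]phenoxy}-3-phenylpropan-1-ol | OCC[C@@H](c1ccccc1)Oc1cc(OCc2ccccc2)c(Cc2ccccc2OCc2ccccc2)c(OCc2ccccc2)c1Cc1ccccc1OCc1ccccc1
F3 | step 7 | (3S)-3-{3,5-bis(benzyloxy)-2,4-bis[2-(benzyloxy)benzyl]-6-bromophenoxy}-3-phenylpropanoic acid | OC(=O)C[C@@H](c1ccccc1)Oc1c(Br)c(OCc2ccccc2)c(Cc2ccccc2OCc2ccccc2)c(OCc2ccccc2)c1Cc1ccccc1OCc1ccccc1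
F4 | step 7 | (3S)-3-{3,5-bis(benzyloxy)-2,4-bis[2-(benzyloxy)benzyl]-6-bromophenoxy}-N-methoxy-N-methyl-3-phenylpropanamide | CON(C)C(=O)C[C@@H](c1ccccc1)Oc1c(Br)c(OCc2ccccc2)c(Cc2ccccc2OCc2ccccc2)c(OCc2ccccc2)c1Cc1ccccc1OCc1ccccc1
F5 | step 1 | methyl 3,5-bis[2-(benzyloxy)benzyl]-2,4,6-trihydroxybenzoate | COC(=O)c1c(O)c(Cc2ccccc2OCc2ccccc2)c(O)c(Cc2ccccc2OCc2ccccc2)c1O
F6 | step 1 | methyl 2,4-bis(benzyloxy)-3,5-bis[2-(benzyloxy)benzyl]-6-hydroxybenzoate | COC(=O)c1c(OCc2ccccc2)c(Cc2ccccc2OCc2ccccc2)c(OCc2ccccc2)c(Cc2ccccc2OCc2ccccc2)c1O
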